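The numbers in the tables come from a simulation from invented constants.

**Read first.** Turn each product reading into a share of its own substrate before comparing runs, because each substrate is half of what is charged.

common to all: left-handed substrate 20 mM; right-handed substrate 20 mM; free catalyst 1.9 mol%
- alpha: coupling partner 2 equiv; impurity 0.10 mM; the very flask that is asked about, followed so far
- theta: coupling partner 2 equiv; impurity 0.050 mM; run made earlier
- flask: coupling partner 2.00 equiv; impurity 0.10 mM; time 8.0 h

alpha run (percent of the left-handed substrate and right-handed substrate together charged)

| time / min | left-handed product / % | right-handed product / % |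
|---|---|---|
| 6.00 | 0 | 0.6 |
| 20.0 | 4.6 | 1.4 |
| 30.0 | 5.3 | 4.4 |
| 50.0 | 7.4 | 3.4 |
| 80.0 | 11.5 | 4.4 |
| 90.0 | 13.5 | 3.9 |

theta run (percent of the left-handed substrate and right-handed substrate together charged)

| time / h | left-handed product / % | right-handed product / % |
|---|---|---|
| 0.500 | 4.5 | 1.5 |
| 1.50 | 12.0 | 5.1 |
| 3.00 | 22.0 | 9.7 |
| 4.00 | 22.9 | 13.0 |
| 6.00 | 31.2 | 16.5 |
| 8.00 | 34.0 | 18.2 |

(readings scatter by 1 percentage point)

- left-handed product and right-handed product together, in percent of the left-handed substrate and right-handed substrate charged together, at 8.0 h
- excess of left-handed product over right-handed product in the product at 8.0 h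
- whether the exchange between left-handed substrate and right-handed substrate keeps pace with the reaction: how far the product's excess at 8.0 h gets from its value without exchange to its value with instant exchange (above 80% keeps pace, below 20% hardly takes part, else lags behind)

- free catalyst is single-handed; left-handed substrate and right-handed substrate are mirror images of each other, charged as a racemate, each of them at the stated concentration
- the analysis behind the earlier runs scatters by 1 percentage point, standard deviation
- an excess is below zero if the other one leads

**Impurity.** If each impurity took one catalyst, alpha's 0.10 mM takes about a quarter of the 0.380 mM of catalyst charged, so by hand alpha falls behind theta. In the readings, alpha has 17.4% at 90.0 min and theta has 17.1% at 1.50 h, a gap inside the scatter.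

**Coupling partner.** By hand, if one is used per product, the 40.0 mM charged matches the 40.0 mM of both substrates. Theta's 52.2% at 8.00 h then leaves about half of it.

**Selectivity factor.** Theta's last reading gives 2.52. This is my apparent selectivity factor: the logarithm of the fraction of left-handed substrate left, over the same logarithm for right-handed substrate, each fraction reckoned as one minus twice the product reading. Theta's reading at 3.00 h gives 2.69, so I read no drift through the scatter. Taking this reading as the ratio of the two rates, with substrates held equal by instant exchange, I reckon the excess at 43.2%, and theta's last reading stands at 30.3%. I commit to theta's total and theta's excess for alpha, and leave exchange open.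

**The forecast.** It gives 53%, an excess of 32% (above mine), and exchange that hardly takes part, since theta “shows no sign of exchange”.

**The result.** The flask gives 50.9% with an excess of 25.0%, and exchange lags behind, 32% of the way.

    coupling partner + free catalyst + left-handed substrate → free catalyst + left-handed product (k = 51.0 M⁻² s⁻¹)
    coupling partner + free catalyst + right-handed substrate → free catalyst + right-handed product (k = 17.0 M⁻² s⁻¹)
    left-handed substrate ⇌ right-handed substrate (k = 2.00 × 10⁻⁵ s⁻¹)
    free catalyst + impurity → spent catalyst (k = 4.50 M⁻¹ s⁻¹)
    left-handed product ⇌ right-handed product (k = 1.30 × 10⁻⁵ s⁻¹)
    2 free catalyst ⇌ resting dimer, settled at all times (K = 1.70 × 10⁵ M⁻¹)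

**Same formula.** At 8.00 h the flask makes left-handed product 3.25 times faster, each step taken net, than it uses it up. The flask's 31.8% of left-handed product and 19.1% of right-handed product give an apparent factor of 2.10, less than the 2.52 read from theta. A neighbouring flask with 4.8 mol% of free catalyst holds 38.4% of left-handed product and 24.9% of right-handed product at 8.00 h, which give an apparent factor of 2.12.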